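**Retrosynthetic overview**
- The target comes from a penta-O-benzyl biflavone by one global hydrogenolysis. The single methoxy group is carried in from acacetin, and benzyl is the only protecting group.
- The 3',8''-biaryl bond is cut by a Suzuki–Miyaura disconnection into an 8-iodo-di-O-benzylacacetin and the 3'-boronate of tri-O-benzylapigenin, made in the same flask from the 3'-bromide.
- The iodide half needs no ring construction: acacetin is benzylated and iodinated at C8.
- The bromide half comes from a 2'-hydroxychalcone (Claisen–Schmidt), whose ring C is closed by I2/DMSO.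
- Ring order: ring C of the bromide half is the only ring built, then the biaryl bond, then deprotection.

Assumption: the target has no stereocentre and its tri-ortho-substituted biaryl axis is taken as configurationally unstable, so no stereocontrol is needed; the benzylated acetophenone and the bromoaldehyde are taken to be catalogue items.

**Route**

Step 1
Reactants: 1 acacetin (5,7-dihydroxy-2-(4-methoxyphenyl)-4H-chromen-4-one)
Product: 2 5,7-bis(benzyloxy)-2-(4-methoxyphenyl)-4H-chromen-4-one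
Conditions: BnBr (3 equiv), K2CO3 (4 equiv), DMF, 80 °C
Reagents that add atoms: benzyl bromide, BrCc1ccccc1
Why: Williamson ether synthesis in which K2CO3 in hot DMF ionises both phenols (the hydrogen-bonded 5-OH needs the heat and the excess halide) and O-benzylation masks them with groups that can later be removed without touching the aryl methyl ether; no stereocentre is formed.

Step 2
Reactants: 2 5,7-bis(benzyloxy)-2-(4-methoxyphenyl)-4H-chromen-4-one
Product: 3 5,7-bis(benzyloxy)-8-iodo-2-(4-methoxyphenyl)-4H-chromen-4-one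
Conditions: NIS (1.1 equiv), TFA (cat.), CH2Cl2/MeCN, 0 °C to rt, dark
Reagents that add atoms: N-iodosuccinimide, O=C1CCC(=O)N1I
Why: Electrophilic aromatic iodination in which a fully 5,7-O-alkylated flavone reacts at C8 (ortho to the 7-ether and the ring oxygen, para to the 5-ether) in preference to C6, which is shielded between two benzyloxy groups, while ring B and C3 are far less nucleophilic; no stereocentre is formed.

Step 3
Reactants: 4 1-[2,4-bis(benzyloxy)-6-hydroxyphenyl]ethan-1-one; 5 4-(benzyloxy)-3-bromobenzaldehyde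
Product: 6 (E)-1-[2,4-bis(benzyloxy)-6-hydroxyphenyl]-3-[4-(benzyloxy)-3-bromophenyl]prop-2-en-1-one
Conditions: KOH (50% aq), EtOH/THF, rt; then dilute HCl
Reagents that add atoms: none
Why: Claisen–Schmidt (crossed aldol) condensation in which the methyl ketone enolate adds to the non-enolisable aldehyde and E1cB loss of water gives the conjugated enone with the thermodynamically favoured (E) geometry; no stereocentre is formed.

Step 4
Reactants: 6 (E)-1-[2,4-bis(benzyloxy)-6-hydroxyphenyl]-3-[4-(benzyloxy)-3-bromophenyl]prop-2-en-1-one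
Product: 8 5,7-bis(benzyloxy)-2-[4-(benzyloxy)-3-bromophenyl]-4H-chromen-4-one, via flavanone 7 (not isolated)
Conditions: I2 (10 mol%), DMSO, 130 °C
Reagents that add atoms: none
Why: Iodine/DMSO oxidative cyclisation in which oxa-Michael addition of the free 2'-phenol gives the racemic flavanone, and α-iodination followed by loss of hydrogen iodide (reoxidised to I2 by DMSO) gives the flavone, so the transient C2 stereocentre is erased.

Step 5
Reactants: 8 5,7-bis(benzyloxy)-2-[4-(benzyloxy)-3-bromophenyl]-4H-chromen-4-one; 3 5,7-bis(benzyloxy)-8-iodo-2-(4-methoxyphenyl)-4H-chromen-4-one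
Product: 10 5,7-bis(benzyloxy)-8-{2-(benzyloxy)-5-[5,7-bis(benzyloxy)-4-oxo-4H-chromen-2-yl]phenyl}-2-(4-methoxyphenyl)-4H-chromen-4-one, via aryl pinacol boronate 9 (not isolated)
Conditions: Pd2(dba)3 (2.5 mol%), XPhos (10 mol%), B2pin2 (1.1 equiv), KOAc, 1,4-dioxane, 100 °C; then 3 (0.9 equiv), aq K3PO4, 100 °C
Reagents that add atoms: bis(pinacolato)diboron, CC1(C)OB(OC1(C)C)B1OC(C)(C)C(C)(C)O1 (supplies the boryl group of 9; none of its atoms remain in 10)
Why: One-pot Miyaura borylation then Suzuki–Miyaura cross-coupling in which zerovalent palladium with the bulky biaryl phosphine turns the aryl bromide into its pinacol boronate and, once the iodide and aqueous K3PO4 are added, forges the hindered 3',8''-biaryl bond; the axis is not configurationally stable and no stereocentre is formed.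

Step 6
Reactants: 10 5,7-bis(benzyloxy)-8-{2-(benzyloxy)-5-[5,7-bis(benzyloxy)-4-oxo-4H-chromen-2-yl]phenyl}-2-(4-methoxyphenyl)-4H-chromen-4-one
Product: 11 podocarpusflavone A (8-[5-(5,7-dihydroxy-4-oxo-4H-chromen-2-yl)-2-hydroxyphenyl]-5,7-dihydroxy-2-(4-methoxyphenyl)-4H-chromen-4-one)
Conditions: H2 (1 atm), 10% Pd/C, THF/MeOH, rt
Reagents that add atoms: none
Why: Catalytic hydrogenolysis cleaves all five benzyl ethers at once, while the aryl methyl ether and the chromone C2=C3 bonds are inert under these mild conditions; no stereocentre is involved.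

**Compound list**
1 | acacetin, 5,7-dihydroxy-2-(4-methoxyphenyl)-4H-chromen-4-one | COc1ccc(-c2cc(=O)c3c(O)cc(O)cc3o2)cc1 | starting material
2 | 5,7-bis(benzyloxy)-2-(4-methoxyphenyl)-4H-chromen-4-one | COc1ccc(-c2cc(=O)c3c(OCc4ccccc4)cc(OCc4ccccc4)cc3o2)cc1 | intermediate
3 | 5,7-bis(benzyloxy)-8-iodo-2-(4-methoxyphenyl)-4H-chromen-4-one | COc1ccc(-c2cc(=O)c3c(OCc4ccccc4)cc(OCc4ccccc4)c(I)c3o2)cc1 | intermediate
4 | 1-[2,4-bis(benzyloxy)-6-hydroxyphenyl]ethan-1-one | CC(=O)c1c(O)cc(OCc2ccccc2)cc1OCc1ccccc1 | starting material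
5 | 4-(benzyloxy)-3-bromobenzaldehyde | O=Cc1ccc(OCc2ccccc2)c(Br)c1 | starting material
6 | (E)-1-[2,4-bis(benzyloxy)-6-hydroxyphenyl]-3-[4-(benzyloxy)-3-bromophenyl]prop-2-en-1-one | O=C(/C=C/c1ccc(OCc2ccccc2)c(Br)c1)c1c(O)cc(OCc2ccccc2)cc1OCc1ccccc1 | intermediate
7 | racemic 5,7-bis(benzyloxy)-2-[4-(benzyloxy)-3-bromophenyl]-2,3-dihydro-4H-chromen-4-one (flavanone) | O=C1CC(c2ccc(OCc3ccccc3)c(Br)c2)Oc2cc(OCc3ccccc3)cc(OCc3ccccc3)c21 | intermediate (not isolated)
8 | 5,7-bis(benzyloxy)-2-[4-(benzyloxy)-3-bromophenyl]-4H-chromen-4-one | O=c1cc(-c2ccc(OCc3ccccc3)c(Br)c2)oc2cc(OCc3ccccc3)cc(OCc3ccccc3)c12 | intermediate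
9 | 5,7-bis(benzyloxy)-2-[4-(benzyloxy)-3-(4,4,5,5-tetramethyl-1,3,2-dioxaborolan-2-yl)phenyl]-4H-chromen-4-one | O=c1cc(-c2ccc(OCc3ccccc3)c(B3OC(C)(C)C(C)(C)O3)c2)oc2cc(OCc3ccccc3)cc(OCc3ccccc3)c12 | intermediate (not isolated)
10 | 5,7-bis(benzyloxy)-8-{2-(benzyloxy)-5-[5,7-bis(benzyloxy)-4-oxo-4H-chromen-2-yl]phenyl}-2-(4-methoxyphenyl)-4H-chromen-4-one | COc1ccc(-c2cc(=O)c3c(OCc4ccccc4)cc(OCc4ccccc4)c(-c4cc(-c5cc(=O)c6c(OCc7ccccc7)cc(OCc7ccccc7)cc6o5)ccc4OCc4ccccc4)c3o2)cc1 | intermediate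
11 | podocarpusflavone A | COc1ccc(-c2cc(=O)c3c(O)cc(O)c(-c4cc(-c5cc(=O)c6c(O)cc(O)cc6o5)ccc4O)c3o2)cc1 | target

**Totals**
Total step count: 6 (steps 4 and 5 each pass through one non-isolated intermediate).
Longest linear sequence: 4 steps (4/5 → 6 → 8 → 10 → 11; the acacetin branch 1 → 2 → 3 → 10 → 11 is equally long).

**Three steps most likely to fail**

Step 2 (C8 iodination). The risk is a C6/C8 mixture or di-iodination that is hard to separate. Fallback: put the iodine in before ring C exists. Setting out from 4, NIS with cat. TsOH in MeCN iodinates ortho to the free, hydrogen-bonded phenol to give 1-[4,6-bis(benzyloxy)-2-hydroxy-3-iodophenyl]ethan-1-one F1. Claisen–Schmidt condensation with 4-methoxybenzaldehyde (KOH, EtOH/THF) gives (E)-1-[4,6-bis(benzyloxy)-2-hydroxy-3-iodophenyl]-3-(4-methoxyphenyl)prop-2-en-1-one F2. I2 (cat.) in DMSO at 130 °C then closes ring C. Because the iodine sits next to the phenol oxygen that becomes O1, it can only end up at C8, and the sequence comes back to the route at 3.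

Step 4 (I2/DMSO oxidative cyclisation). The risk is that hot hydrogen iodide cleaves the peri 5-O-benzyl ether, or that the hindered chalcone stalls at flavanone 7. Fallback: a Baker–Venkataraman route in place of chalcone oxidation. Setting out from 5, Pinnick oxidation (NaClO2, NaH2PO4, 2-methyl-2-butene, t-BuOH/H2O) gives 4-(benzyloxy)-3-bromobenzoic acid F3. Steglich esterification with 4 (EDC·HCl, DMAP, CH2Cl2) gives 2-acetyl-3,5-bis(benzyloxy)phenyl 4-(benzyloxy)-3-bromobenzoate F4. KOH in pyridine at 50 °C moves the aroyl group from O to C to give 1-[2,4-bis(benzyloxy)-6-hydroxyphenyl]-3-[4-(benzyloxy)-3-bromophenyl]propane-1,3-dione F5. Cat. TsOH in toluene at 90 °C cyclodehydrates it, and the sequence comes back to the route at 8, already at the flavone oxidation level and without any oxidant.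

Step 5 (one-pot borylation and hindered Suzuki coupling). The risks are protodeboronation of 9, homocoupling of 3 through leftover diboron, and slow coupling of two bulky, poorly soluble flavones. Fallback: make the biaryl bond on a small partner and build the second flavone afterwards. Setting out from 5, Miyaura borylation (B2pin2, PdCl2(dppf), KOAc, 1,4-dioxane, 90 °C) gives 4-(benzyloxy)-3-(4,4,5,5-tetramethyl-1,3,2-dioxaborolan-2-yl)benzaldehyde F6, which is isolated and purified. Suzuki–Miyaura coupling with 3 (Pd(OAc)2, SPhos, K3PO4, toluene/H2O, 90 °C) gives 4-(benzyloxy)-3-[5,7-bis(benzyloxy)-2-(4-methoxyphenyl)-4-oxo-4H-chromen-8-yl]benzaldehyde F7. Claisen–Schmidt condensation with 4 (KOH, EtOH/THF, rt) gives 5,7-bis(benzyloxy)-8-{2-(benzyloxy)-5-[(E)-3-[2,4-bis(benzyloxy)-6-hydroxyphenyl]-3-oxoprop-1-en-1-yl]phenyl}-2-(4-methoxyphenyl)-4H-chromen-4-one F8. I2 (cat.) in DMSO at 130 °C closes the second ring C, and the sequence comes back to the route at 10.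

**Further compounds**
F1 | step 2 | 1-[4,6-bis(benzyloxy)-2-hydroxy-3-iodophenyl]ethan-1-one | CC(=O)c1c(O)c(I)c(OCc2ccccc2)cc1OCc1ccccc1
F2 | step 2 | (E)-1-[4,6-bis(benzyloxy)-2-hydroxy-3-iodophenyl]-3-(4-methoxyphenyl)prop-2-en-1-one | COc1ccc(/C=C/C(=O)c2c(O)c(I)c(OCc3ccccc3)cc2OCc2ccccc2)cc1
F3 | step 4 | 4-(benzyloxy)-3-bromobenzoic acid | O=C(O)c1ccc(OCc2ccccc2)c(Br)c1
F4 | step 4 | 2-acetyl-3,5-bis(benzyloxy)phenyl 4-(benzyloxy)-3-bromobenzoate | CC(=O)c1c(OC(=O)c2ccc(OCc3ccccc3)c(Br)c2)cc(OCc2ccccc2)cc1OCc1ccccc1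
F5 | step 4 | 1-[2,4-bis(benzyloxy)-6-hydroxyphenyl]-3-[4-(benzyloxy)-3-bromophenyl]propane-1,3-dione | O=C(CC(=O)c1c(O)cc(OCc2ccccc2)cc1OCc1ccccc1)c1ccc(OCc2ccccc2)c(Br)c1
F6 | step 5 | 4-(benzyloxy)-3-(4,4,5,5-tetramethyl-1,3,2-dioxaborolan-2-yl)benzaldehyde | O=Cc1ccc(OCc2ccccc2)c(B2OC(C)(C)C(C)(C)O2)c1
F7 | step 5 | 4-(benzyloxy)-3-[5,7-bis(benzyloxy)-2-(4-methoxyphenyl)-4-oxo-4H-chromen-8-yl]benzaldehyde | COc1ccc(-c2cc(=O)c3c(OCc4ccccc4)cc(OCc4ccccc4)c(-c4cc(C=O)ccc4OCc4ccccc4)c3o2)cc1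
F8 | step 5 | 5,7-bis(benzyloxy)-8-{2-(benzyloxy)-5-[(E)-3-[2,4-bis(benzyloxy)-6-hydroxyphenyl]-3-oxoprop-1-en-1-yl]phenyl}-2-(4-methoxyphenyl)-4H-chromen-4-one | COc1ccc(-c2cc(=O)c3c(OCc4ccccc4)cc(OCc4ccccc4)c(-c4cc(/C=C/C(=O)c5c(O)cc(OCc6ccccc6)cc5OCc5ccccc5)ccc4OCc4ccccc4)c3o2)cc1
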